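| flask | substrate | partner | temperature | remark | time |
|---|---|---|---|---|---|
| ochre | 0.027 M | 0.90 equiv | 55 °C | run made earlier |  |
| blue | 0.013 M | 0.90 equiv | 66 °C | run made earlier |  |
| teal | 0.020 M | 0.90 equiv | 55 °C | run made earlier |  |
| midnight | 0.027 M | 0.900 equiv |  | everything together at the start at 40 °C, warmed to 60 °C at 50 min | 80 min |
| dusk | 0.027 M | 0.900 equiv | 60 °C | everything together at the start | 80 min |
| noon | 0.027 M (fed, over 50 min) | 0.900 equiv | 60 °C | all else is in the flask from the start; the feed brings no volume worth counting | 80 min |
| spring | 0.027 M | 0.900 equiv (fed, over 50 min) |  | the addition at 40 °C, then warmed to 60 °C; the feed brings no volume worth counting | 80 min |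

| run | time / min | target / % | substrate / % |
|---|---|---|---|
| ochre | 6.00 | 42 | 8 |
| ochre | 10.0 | 43 | 1 |
| ochre | 20.0 | 44 | 0 |
| ochre | 30.0 | 44 | 1 |
| ochre | 50.0 | 45 | 3 |
| ochre | 80.0 | 43 | 1 |
| blue | 4.00 | 23 | 3 |
| blue | 6.00 | 25 | 0 |
| blue | 10.0 | 19 | 0 |
| blue | 20.0 | 24 | 1 |
| blue | 30.0 | 20 | 1 |
| blue | 50.0 | 26 | 0 |
| teal | 8.00 | 38 | 6 |
| teal | 15.0 | 37 | 1 |
| teal | 25.0 | 38 | 0 |
| teal | 30.0 | 40 | 0 |
| teal | 40.0 | 39 | 0 |
| teal | 50.0 | 38 | 0 |

(scatter of a reading: 2 percentage points)



- the flask that comes out highest in amount of target, in percent of the substrate charged, or "all alike" when all lie within 1.5 percentage points (midnight / dusk / noon / spring / all alike)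
- target at the end, in percent of the substrate charged, midnight
- target at the end, in percent of the substrate charged, dusk
- target at the end, in percent of the substrate charged, noon
- target at the end, in percent of the substrate charged, spring

In a one-step world every substrate lost returns as target up to the partner charged, yet the ochre run reads 44% at 20.0 min with substrate at 0%. So substrate has a second exit, which I take as first order. Its rate then compares with the partner path through one constant, c*, and the target's share at any moment, the instantaneous selectivity, is:

share = c(partner) / (c(partner) + c*)

The level of partner drifts down as the substrate goes, so I apply the share at the midway level, the mean of the partner at start and at finish, and solve for c* from each plateau: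

ochre: plateau 44.0%, c* = 0.0234 M

teal: plateau 38.7%, c* = 0.0223 M

blue: plateau 22.8%, c* = 0.0346 M

Ochre and teal are two separate ways to one number: they differ in substrate and both run at 55 °C, and they agree, so I trust 0.0228 M. Blue parts from them, higher, and since concentration did not move c* between ochre and teal, I charge that gap to blue's temperature. Taking ln c* as straight in temperature, from ochre's value at its temperature to blue's at its own, gives two more values:

0.0279 M at 60 °C, 0.0137 M at 40 °C

The first is the break-even partner concentration, the partner level at which substrate leaves by both exits equally fast.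

The midway share then gives dusk 40.3%. Midnight, if its substrate leaves in the cold, gives 55.2%. Noon equals dusk for me provided partner stands still, and partner is not among the readings. Spring I leave without a figure.

The forecast names midnight highest, with midnight 55%, dusk 40%, noon 40% and spring 27%, holding that “feeding substrate changes nothing”.

The flasks give midnight 57.3%, dusk 40.7%, noon 28.5% and spring 23.4%, so noon lies 12 percentage points below dusk, where I had them equal.

    substrate + partner → target (k = 16.0 M⁻¹ min⁻¹, Ea = 47.0 kJ mol⁻¹)
    2 substrate → side product B (k = 1.10 M⁻¹ min⁻¹, Ea = 74.0 kJ mol⁻¹)
    partner → decomposed reagent (k = 0.0240 min⁻¹, Ea = 93.0 kJ mol⁻¹)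
    substrate → side product A (k = 0.380 min⁻¹, Ea = 84.0 kJ mol⁻¹)
    (constants at 60 °C)

In noon, partner averages 0.0111 M over the feed, and at that level c* gives a share of 28.5%. When noon's feed ends at 50.0 min, substrate stands at 4.51% of its charge and partner at 14.0% of its own. That is a share of 10.9%, which I reckon as worth 0.492% of the substrate charged as further target. At 800 min noon's target reads 28.5%, while partner has fallen from 6.53% to 0% and decomposed reagent has climbed from 0.0150 M to 0.0166 M.

Spring's 23.4%, at the break-even concentration of 0.0137 M for 40 °C, means a mean partner of 0.00418 M. Spring's neighbour with 0.540 equiv should hold 0.00251 M and give 15.5%; the computed neighbour gives 16.6%.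

The numbers in the tables were generated by integration for substances that don't exist; scatter was added.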